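The first half-life of starting material through dimerising, 4.89 h, is shorter than the 11.1 h time constant of reagent crossing into the reaction phase.

starting material 0.40 M; reagent in the second phase 1.30 equiv; time 12 h; volume of the second phase over the first 1.0

    reagent in the reaction phase ⇌ reagent in the second phase, rate k1*([reagent in the reaction phase] - [reagent in the second phase]/K1) per volume of the first phase (K1 = 0.753, k1 = 6.43 × 10⁻⁴ min⁻¹)
    starting material + reagent in the reaction phase → target (k2 = 0.00396 M⁻¹ min⁻¹)
    target ⇌ product in the second phase, rate k3*([target] - [product in the second phase]/K3) per volume of the first phase (K3 = 0.13, k3 = 0.00202 min⁻¹)
    target → decomposed product (k4 = 7.15 × 10⁻⁴ min⁻¹)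
    reagent in the reaction phase + target → over-reaction product A (k5 = 0.00371 M⁻¹ min⁻¹)
    2 starting material → homo dimer (k6 = 0.00426 M⁻¹ min⁻¹)
    target → over-reaction product B (k7 = 7.84 × 10⁻⁷ min⁻¹)

* how much target and product in the second phase together there is at 12 h, in percent of the starting material charged
* part of the starting material charged that has reacted at 12 h

- percent here means starting material units held: one homo dimer counts as two
- what is said of target includes product in the second phase
- for a step with 2 of a species take k times the square, and two of it per event
- in the second phase: reagent in the second phase, product in the second phase; everything else is in the first
- charges count per volume of the first phase; a concentration in a rate is the amount of a species over the volume of its own phase; every rate counts per litre of the first phase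
- run time (flask): 12 h

I count turnovers. With dimerising taken by itself, the first half-life lengthens as starting material thins, so the fraction left is one over (one plus elapsed time over that first half-life). My dimer count is the run time divided by the first half-life:

dimer count = 12 h / 4.89 h = 2.45

Ignoring what it spends, reagent in the reaction phase climbs towards its partition level, 0.297 M. It behaves as if it stood there from the start but arrived after a lag:

lag = 7.34 h

To starting material this reagent is a pseudo-first-order loss, which gives a reagent count:

reagent count = 0.00396 M⁻¹ min⁻¹ × 0.297 M × (run time − lag) = 0.328

On a logarithmic scale, the loss of starting material is 1.24 from dimerising, more than the 0.328 from reagent. Multiplying the two surviving fractions, I expect this part reacted: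

reacted = 79.1 %

For target, I multiply the reagent count by the fraction left after dimerising at mid-run, 0.449, and by the fraction surviving decomposition from mid-run to the end, 0.773:

target = 11.4 %

The forecast gives 9.2 % and 76 %, on the ground that “the second-order homo-dimerisation uses up most of the starting material before much reagent is available”. My target figure is higher than the forecast's.

The flask gives 7.63 % of target and 76.4 % reacted, so the forecast holds within its margin, and its target figure and mine both stand above the flask's. At 12.0 h this flask holds 65.8 % as homo dimer, while the dimer count taken by itself gives 71.0 %, more than that reading.

With 0.10 M of starting material and the same equivalents and time, the dimer count falls to 0.613 and the reagent count to 0.0820. I reckon 42.9 % reacted and 4.85 % target. That flask gives 42.0 % and 4.37 %.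

The rate constants are invented; the run is a simulation.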